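The numbers in the tables stem from a simulated flask with constants of no real substance; noise was put on by code.

Late on, the north-west run stood still at 73.8 % of its starting material charged, with 26.2 % of that charge unturned and 69.2 % of its coupling partner unused, so I suspected the catalyst. But a plateau says little about mid-run, and the north run could.

| flask | starting material | coupling partner | free catalyst | time |
|---|---|---|---|---|
| west | 0.500 M | 0.400 M | 0.00500 M |  |
| north | 0.250 M | 0.150 M | 0.00500 M |  |
| north-west | 0.500 M | 1.20 M | 0.00500 M |  |
| north-east | 0.500 M | 0.130 M | 0.0100 M | 140 min |

| run | time / min | [product] / M |
|---|---|---|
| west run | 28 | 0.234 |
| west run | 56 | 0.313 |
| west run | 84 | 0.338 |
| west run | 110 | 0.348 |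
| west run | 140 | 0.354 |
| north run | 28 | 0.101 |
| north run | 56 | 0.138 |
| north run | 84 | 0.140 |
| north run | 110 | 0.143 |
| north run | 140 | 0.153 |
| north-west run | 28 | 0.338 |
| north-west run | 56 | 0.367 |
| north-west run | 84 | 0.371 |
| north-west run | 110 | 0.368 |
| north-west run | 140 | 0.369 |

(standard deviation of a reading: 0.003 M)

- reaction order in [coupling partner] at the outset, round the charge of the west run, defined at two percent of the starting material turned into product
- reaction order in [starting material] at the outset, round the charge of the west run, defined at two percent of the starting material turned into product (one fixed amount of product, the same in the runs compared)
- the north run starts with 0.250 M less of starting material and of coupling partner than the west run, and with no product. Compared where both hold the same amount of starting material, once fifteen percent of what the north run was charged with has turned into product, is the north run faster, slower or alike (within a tenth)?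
- product in the north-east run at 140 min, as a share of the starting material charged
- which of these the readings show (the product speeds the reaction / the product kills the catalyst / the loaded catalyst dies / nothing beyond the main steps / the second partner pairs with itself / the second partner is lost in pairs)

- Overall: starting material + coupling partner -> product, with free catalyst as catalyst.
- Constant volume, constant temperature.
- Bound and free are read together.
- "The second partner" is coupling partner.
- An order is taken over about fifteen percent of the charge, up and down.

The north run is charged as the west run stands once half of the west starting material has turned, but it holds no product: a same-excess comparison. So I timed one stretch in both. The north run turned 20.2 % of the west charge in its first 28 min. The west run, from 28 min to 84 min, turned 20.8 % of it and took 56.0 min, so the north run went faster. I call the north run's average rate over the west run's on that matched stretch the stretch ratio, and I read it as 1.94. The compositions were close, so I took it as working catalyst in the north run over that in the west run.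

I then used it on the north-east run, where the coupling partner is the limiting reagent at 26.0 % of the starting material. As a harsh allowance I divided that run's catalyst by the ratio, which left 1.03 times the north run's charge. The north run had turned 92.0 % of its partner by 56 min, so my own reckoning, separate from the forecast, was the ceiling set by that partner's charge: 26.0 % at 140 min.

The forecast gave orders of 0.6 in coupling partner and 0.9 in starting material, the north run faster, 25.8 %, and this verdict: the loaded catalyst dies. Its ground was “the loss tracks turnover, not time”. Its 25.8 % stands below my ceiling of 26.0 %.

The flask gave 0.68 and 0.21, the north run faster, 26.0 %, and this verdict: the product kills the catalyst.

    free catalyst + starting material → catalyst-substrate complex (26.22 M⁻¹ min⁻¹)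
    catalyst-substrate complex + coupling partner → loaded catalyst (10.32 M⁻¹ min⁻¹)
    loaded catalyst → product + free catalyst (20.40 min⁻¹)
    free catalyst + product → spent catalyst + product (0.4404 M⁻¹ min⁻¹)

We parted on the verdict. The north run's lead, my stretch ratio of 1.94, belongs to the step in which product turns free catalyst into spent catalyst: at equal starting material the rate of the north run over the west run is 1.9 with that step and 1.0 without it. In the north-east run, where I had allowed the same loss of 1.94, that step changes nothing: product stands at 26.0 % with it and 26.0 % without it.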